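## The problem

The target is a cembrane-type diterpenoid in which a δ-lactone bridges a 14-membered carbocycle. With the lactone numbered C2(CH3)–C3(=O)–O–C4–C5–C6 and the carbocycle C6–C7–…–C17–C4, it carries a trisubstituted epoxide at C9–C10, a tertiary allylic hydroperoxide at C13 beside an E C14=C15 alkene, and a tertiary alcohol at C17; the two rings share C4–C5–C6. There are seven stereocentres (2S, 4R, 6R, 9S, 10S, 13S, 17S). C6 is the only all-carbon centre and is insulated from both oxygenated pairs by CH2 groups, so it cannot be trusted to control them. C4 and C17 are adjacent and can be tied together by a stereospecific epoxide opening. C2 is enolisable, and in the target the C2 methyl, the C6 chain and the C4 substituent are all equatorial on the lactone, so C2 can be left to thermodynamic control. C13 has no directing neighbour and must be set last by the conformation of the finished ring. The hydroperoxide will not survive reductants, strong base or transition metals; the C9–C10 epoxide is acid-labile; and the lactone limits carbanion chemistry to nucleophiles no more basic than a sulfone anion or an allylic ylide. The enabling feature is that the pairs C4/C17 and C9/C10 correspond to two E trisubstituted alkenes, C4=C17 and C9=C10, on the two arms of C6. Each can carry a primary allylic hydroxyl (at C16 and at C11), and in the standard drawing of an allylic alcohol both need oxygen on the same face.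

## Retrosynthesis

**33 ⇒ 32 (C13–O bond).** The hydroperoxide is removed first, with the alkene moved back from C14=C15 to C13=C14. A tertiary centre cannot be substituted stereospecifically by a peroxide nucleophile, and no O–O bond would survive the reductive and basic steps of ring construction, so a Schenck ene reaction on macrocycle 32 is the only direct access. The precursor has one stereocentre and one sensitive group fewer. The forward step must put oxygen on C13 rather than C14, take hydrogen from C15, and choose the right face.

**32 ⇒ 31 (C2).** C2 is disconnected as a thermodynamic problem: 31 is the same macrocycle as a pair of C2 epimers, converged by enolisation. This removes any need to control C2 when it is created.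

**31 ⇒ 30 ⇒ 29 (C15–C16, ring opening).** The carbocycle is cut between C15 and C16. C16 is then the CH2 terminus of a C16–C17 epoxide whose opening releases the C17 hydroxyl with its configuration intact. C15 is an allylic CH2 next to the CH end of the alkene, so a phenylsulfonyl group there stabilises the carbanion. Its later reductive removal passes through an allyl system with a secondary (C15) and a tertiary (C13) terminus, which is protonated at C15 and leaves C13=C14 in place. Cutting C11–C12 instead would put the sulfone on C12, where both allyl termini are secondary and removal cannot distinguish a C12=C13 from a C13=C14 alkene. Forming C13=C14 itself (metathesis or olefination) would give no control of geometry. Precursor 29 is acyclic. The forward reaction must cyclise at high dilution and ignore the lactone.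

**29 ⇒ 27 ⇒ 26 ⇒ 25 ⇒ 19 + 24 (C11–C12).** The C11–C12 single bond is traced back to a C11=C12 alkene (25) made by Wittig reaction of epoxy aldehyde 19 with the C5 phosphonium salt 24, then saturated with diimide (26). This leaves no anion-stabilising group on C12 and never touches C13=C14, whose E geometry is bought with 24. The cut divides the molecule into a C15 piece holding all five early stereocentres and a C5 piece. The forward steps need a ylide that reacts only with the aldehyde, and a reductant that tells a disubstituted from a trisubstituted alkene.

**24 ⇒ 22 ⇒ 21 ⇒ 20.** The C5 unit comes from prenol (20). SeO2 oxidation of its silyl ether 21 functionalises the methyl group trans to the chain and gives the E allylic alcohol 22.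

**19 ⇒ 18 ⇒ 16.** No skeletal bond is cut. The two primary alcohols of triol 16 are told apart because only C16–OH belongs to a 1,2-diol: selective sulfonylation and closure give the C16–C17 epoxide (18), and the remaining C11–OH is oxidised (19).

**16 ⇒ 15 ⇒ 14 (lactone O–C4 bond).** The lactone is cut at its alkyl C–O bond, not the acyl one. The carboxyl oxygen of acid 15 attacks C4 of a C4–C17 epoxide in a 6-exo SN2 opening. C4 must therefore be made with the opposite configuration (S) and is inverted to R, while the epoxide oxygen stays on C17 as the tertiary alcohol. This cut also differentiates the two epoxy alcohols of 14, since only one has the acid within reach.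

**14 ⇒ 13 (four C–O bonds; the key disconnection).** Both epoxides are removed together to give bis-allylic diol 13. One catalyst and one tartrate set C4, C17, C9 and C10. The precursor has a single stereocentre that matters (C6) and two alkenes of defined geometry.

**13 ⇒ 12 ⇒ 11 ⇒ 10 ⇒ 9 ⇒ 8 ⇒ 7.** Functional-group changes only. The C3 carboxyl comes from the terminal carbon of an isopropenyl group (hydroboration of 9, oxidation to 11, allyl ester 12), with the allylic alcohols silylated meanwhile. C2 is created here without control, so 10–31 are C2-epimer pairs. The allylic alcohols of 8 come from the enoates of 7.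

**7 ⇒ 5 ⇒ 3 ⇒ 2 ⇒ 1.** C9=C10 is cut by a Horner–Wadsworth–Emmons reaction with 6 and C4=C17 by a Wittig reaction with 4, leaving keto aldehyde 3. Reconnecting C4 and C9 as a ring alkene gives (R)-limonene (1), which supplies C6 in the correct configuration and the isopropenyl group as the masked C2–C3 unit.

## Roads not taken

**Alternative 1:** The carbocycle is cut at C11–C12. In the forward step LiN(SiMe3)2 deprotonates the C12 allylic phenyl sulfone of open-chain iodide A1, and the carbanion displaces the C11 iodide beside the epoxide to give macrocyclic sulfone A2.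
- Merits: SN2 displacement of a primary iodide is faster and better precedented as a ring closure than the epoxide opening of step 22, and it can be run cold, which the lactone favours. In this respect it is the better road.
- Weak points: the sulfone sits on C12, and its reductive removal from A2 goes through an allyl system with two secondary termini (C12 and C14), with no bias between the C13=C14 and C12=C13 alkenes. The C17 hydroxyl needs a silyl group that must come off later, and the C15–C16 bond has to be made earlier in a separate operation. The strategy itself does not say where the five stereocentres of A1 come from.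
- Comparison: the chosen plan sets against the faster closure a sulfone position that is removed without allylic ambiguity, a closure that unveils the C17 hydroxyl without a protecting group, and one catalytic step for four stereocentres.

**Alternative 2:** The lactone is cut at C4–C5 and O–C3. A complex of Ti(OiPr)4 and BINOL joins α-benzoyloxy aldehyde A3 with silyloxy diene A4 in a hetero-Diels–Alder reaction to give dihydropyranone A5.
- Merits: it is convergent, builds the lactone ring with its C2 methyl in one catalytic step, and sets C4 by catalyst control beside a C17 centre that is already in place.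
- Weak points: in A5, C2 and C6 are sp2 and C6 carries a methoxy group where the target has the C7 chain. C6 and C2 would have to be created afterwards on a tetrasubstituted enol ether (exchange of the methoxy group for carbon, then a reduction that must deliver the trans C2/C6 relationship without touching the other alkenes). C17 in A3 needs its own asymmetric step, and the catalyst must override the adjacent quaternary centre bearing a benzoate.
- Comparison: it is more convergent than the chosen plan, but it leaves the hardest centre of the lactone (C6) unsolved, whereas the chosen plan takes C6 from limonene.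

**Alternative 3:** C6–C7 and C2–CH3 are cut. CuBr·SMe2 with a Josiphos-type ferrocenyl diphosphine adds Grignard reagent A7 to E thioenoate A6, and the magnesium enolate is methylated by CH3I to give thioester A8.
- Merits: C6 and C2 are set together, by the catalyst and with the trans relationship the target needs, so C2 needs no later equilibration. Here it is better than the chosen plan, and it joins two large fragments.
- Weak points: A6 already needs the C4/C17 diol (as acetonide) from a separate asymmetric oxidation, and the C9–C10 epoxide must still be made after removal of the 4-methoxybenzyl group, so three stereo-inducing operations replace one. The catalyst must work beside the stereocentre already present in A6, alkylation of magnesium thioester enolates is sluggish, and A8 carries three different protecting groups to be unpicked.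
- Comparison: the chosen plan accepts a C2-epimer pair and one equilibration, and in return gets C6 from the chiral pool and both oxygenated pairs from a single reagent-controlled step.

Key step: step 11

Remark: atom numbers of the target are used for all intermediates; compounds 10–31 are pairs of C2 epimers (SMILES written without a C2 descriptor) that converge in step 24.

## Route

Step 1
Reactants: 1 (R)-limonene
Product: 2 (4R)-limonene 1,2-oxide (epoxide diastereomers)
Conditions: mCPBA, CH2Cl2, 0 °C
Reagents that add atoms: 3-chloroperoxybenzoic acid, OOC(=O)c1cccc(Cl)c1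
Why: Prilezhaev epoxidation; the trisubstituted ring alkene is much more nucleophilic than the isopropenyl group, and the epoxide configuration is immaterial because both carbons become carbonyls in step 2.

Step 2
Reactants: 2 (4R)-limonene 1,2-oxide
Product: 3 (3R)-6-oxo-3-(prop-1-en-2-yl)heptanal
Conditions: H5IO6, THF/H2O, 0 °C to rt
Reagents that add atoms: water, O
Why: Periodic acid hydrolyses the epoxide and cleaves the glycol in one flask (Malaprade cleavage), a known route from limonene oxide to this keto aldehyde; C6 is not enolisable and the isopropenyl group is untouched.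

Step 3
Reactants: 3 (3R)-6-oxo-3-(prop-1-en-2-yl)heptanal; 4 ethyl 2-(triphenylphosphoranylidene)propanoate
Product: 5 ethyl (2E,5R)-2-methyl-8-oxo-5-(prop-1-en-2-yl)non-2-enoate
Conditions: CH2Cl2, rt
Reagents that add atoms: none
Why: Wittig olefination with a stabilised α-methyl ylide, which reacts with the aldehyde and not with the methyl ketone and gives the E C4=C17 enoate.

Step 4
Reactants: 5 keto enoate; 6 triethyl phosphonoacetate
Product: 7 diethyl (2E,5R,8E)-2,8-dimethyl-5-(prop-1-en-2-yl)deca-2,8-dienedioate
Conditions: NaH, THF, 0 °C to rt
Reagents that add atoms: none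
Why: Horner–Wadsworth–Emmons olefination of the methyl ketone; the E C9=C10 enoate should predominate as with other methyl ketones, and the minor Z isomer is removed by chromatography here or at diol 8.

Step 5
Reactants: 7 diester
Product: 8 (2E,5R,8E)-2,8-dimethyl-5-(prop-1-en-2-yl)deca-2,8-diene-1,10-diol
Conditions: i-Bu2AlH, CH2Cl2, −78 °C
Reagents that add atoms: none
Why: 1,2-Reduction of both enoates by the aluminium hydride gives the allylic alcohols without touching alkene geometry or the isopropenyl group.

Step 6
Reactants: 8 diol
Product: 9 (2E,5R,8E)-1,10-bis(tert-butyldimethylsilyloxy)-2,8-dimethyl-5-(prop-1-en-2-yl)deca-2,8-diene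
Conditions: TBSCl, imidazole, DMF, rt
Reagents that add atoms: tert-butyldimethylsilyl chloride, CC(C)(C)[Si](C)(C)Cl
Why: Standard silylation; it keeps the hydroxyls from consuming borane in step 7 and from being oxidised in step 8.

Step 7
Reactants: 9 bis-silyl ether
Product: 10 (2RS,3R,6E)-8-(tert-butyldimethylsilyloxy)-3-[(2E)-4-(tert-butyldimethylsilyloxy)-3-methylbut-2-en-1-yl]-2,6-dimethyloct-6-en-1-ol
Conditions: 9-BBN, THF, 0 °C to rt; then NaOH, H2O2
Reagents that add atoms: hydrogen peroxide, OO
Why: Hydroboration–oxidation; 9-BBN adds to the 1,1-disubstituted alkene far faster than to trisubstituted ones and puts boron on the terminal carbon. C2 forms without control because C6 carries two near-identical CH2 arms, so 10 is a C2-epimer pair.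

Step 8
Reactants: 10 primary alcohol
Product: 11 the corresponding oct-6-enoic acid (C3 carboxylic acid; C2 epimers)
Conditions: TEMPO (cat.), PhI(OAc)2, MeCN/H2O, rt
Reagents that add atoms: water, O
Why: Oxoammonium (TEMPO) oxidation through the aldehyde hydrate to the acid; silyl ethers and trisubstituted alkenes tolerate it.

Step 9
Reactants: 11 acid
Product: 12 allyl ester of 11 (C2 epimers)
Conditions: allyl bromide, K2CO3, DMF, rt
Reagents that add atoms: allyl bromide, C=CCBr
Why: SN2 O-alkylation of the carboxylate; the allyl ester can later be removed under neutral conditions in the presence of two epoxy alcohols, which aqueous hydroxide would put at risk of Payne rearrangement.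

Step 10
Reactants: 12 allyl ester bis-silyl ether
Product: 13 allyl (2RS,3R,6E)-8-hydroxy-3-[(2E)-4-hydroxy-3-methylbut-2-en-1-yl]-2,6-dimethyloct-6-enoate
Conditions: Bu4NF, AcOH, THF, rt
Reagents that add atoms: none
Why: Fluoride desilylation, buffered so that the ester and C2–H see no free alkoxide; it releases the two allylic alcohols for step 11.

Step 11
Reactants: 13 bis-allylic diol allyl ester
Product: 14 bis-epoxy diol allyl ester (4S,6R,9S,10S,17S; C2 epimers): C4–C17 and C9–C10 epoxides, C16 and C11 primary alcohols
Conditions: Ti(OiPr)4 (20 mol %), L-(+)-diethyl tartrate (24 mol %), t-BuOOH (decane), 4 Å molecular sieves, CH2Cl2, −20 °C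
Reagents that add atoms: tert-butyl hydroperoxide, CC(C)(C)OO
Why: Sharpless asymmetric epoxidation run on both allylic alcohols in one flask. Each carbinol exchanges onto the dimeric titanium tartrate as an alkoxide beside a titanium-bound tert-butyl peroxide, and the peroxide oxygen is transferred within the complex to the alkene face the tartrate exposes. The closest known cases are geraniol (3-methyl) and E 2-methyl-2-alken-1-ols, both of which give 2S,3S epoxy alcohols with L-(+)-tartrate. Each oxirane closes by concerted syn addition of one oxygen atom across the alkene, both C–O bonds forming in one event, so the E geometry becomes the trans arrangement of the chains on C4/C17 and on C9/C10. C4 and C17 (both S) and C9 and C10 (both S) are set by the tartrate alone; drawn with the carbinol carbon at the lower right, both alkenes need oxygen on the same face, so one tartrate serves both. The step needs reagent control over the C6 centre, which is secured because C6 is homoallylic to one alkene and one carbon further from the other and both alkenes belong to the best substrate classes. It also needs chemoselectivity against the allyl ester alkene, which has no directing hydroxyl. Molecular sieves and −20 °C keep the catalyst turning over and protect the epoxy alcohols, whose C9 and C17 are fully substituted, from titanium-assisted opening.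

Step 12
Reactants: 14 bis-epoxy diol allyl ester
Product: 16 lactone triol (4R,6R,9S,10S,17S; C2 epimers): δ-lactone closed at C4 and C17(CH3)(OH)CH2OH side chain and C9–C10 epoxide bearing C11H2OH, via bis-epoxy diol acid 15 (not isolated)
Conditions: Pd(PPh3)4 (cat.), morpholine, THF, rt; then Ti(OiPr)4, CH2Cl2 (dilute), 0 °C to rt
Reagents that add atoms: none
Why: Tsuji–Trost deallylation, then titanium-mediated opening of a 2,3-epoxy alcohol at its C3 position (here C4) by the carboxylic acid, intramolecular and 6-exo. SN2 attack inverts C4 from S to R while the C17–O bond is untouched; dilution disfavours intermolecular opening of the C9–C10 epoxy alcohol.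

Step 13
Reactants: 16 lactone triol
Product: 18 lactone bearing the C16–C17 terminal epoxide and free C11 hydroxyl (4R,6R,9S,10S,17S; C2 epimers), via C16 monotosylate 17 (not isolated)
Conditions: TsCl, Bu2SnO (cat.), Et3N, CH2Cl2, 0 °C; then DBU, rt
Reagents that add atoms: none
Why: Stannylene-acetal-catalysed sulfonylation is specific for the primary hydroxyl of a 1,2-diol, so C16–OH is tosylated and C11–OH is not. DBU then closes the epoxide by 3-exo-tet displacement through the C17 oxygen, which keeps the C17 configuration.

Step 14
Reactants: 18 epoxy alcohol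
Product: 19 C11 epoxy aldehyde (C9–C10 epoxide unchanged, C10 bearing CHO; C2 epimers)
Conditions: Dess–Martin periodinane, NaHCO3, CH2Cl2, 0 °C to rt
Reagents that add atoms: none
Why: Dess–Martin oxidation of a 2,3-epoxy alcohol to the epoxy aldehyde under buffered conditions; C10 is an oxirane carbon and does not enolise.

Step 15
Reactants: 20 3-methylbut-2-en-1-ol (prenol)
Product: 21 tert-butyldimethyl[(3-methylbut-2-en-1-yl)oxy]silane
Conditions: TBSCl, imidazole, CH2Cl2, rt
Reagents that add atoms: tert-butyldimethylsilyl chloride, CC(C)(C)[Si](C)(C)Cl
Why: Standard silylation of a primary allylic alcohol.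

Step 16
Reactants: 21 prenyl silyl ether
Product: 22 (2E)-4-(tert-butyldimethylsilyloxy)-2-methylbut-2-en-1-ol
Conditions: SeO2 (cat.), t-BuOOH, CH2Cl2, rt
Reagents that add atoms: tert-butyl hydroperoxide, CC(C)(C)OO
Why: SeO2 allylic oxidation (ene reaction then [2,3]-sigmatropic shift) of a prenyl group, known to functionalise the methyl group trans to the chain, which gives the E allylic alcohol.

Step 17
Reactants: 22 E allylic alcohol
Product: 24 [(2E)-4-(tert-butyldimethylsilyloxy)-2-methylbut-2-en-1-yl]triphenylphosphonium bromide, via allylic bromide 23 (not isolated)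
Conditions: CBr4, PPh3, CH2Cl2, 0 °C; then PPh3, MeCN, 60 °C
Reagents that add atoms: carbon tetrabromide, BrC(Br)(Br)Br; triphenylphosphine, c1ccc(cc1)P(c1ccccc1)c1ccccc1
Why: Appel bromination (SN2, no allylic shift) followed by quaternisation with PPh3; the silyl ether at the far end is a poor leaving group and will not be expelled from the ylide.

Step 18
Reactants: 19 epoxy aldehyde; 24 phosphonium bromide
Product: 25 C11=C12 diene (C11=C12 E/Z mixture, C13=C14 E, C15 silyl ether; C2 epimers)
Conditions: NaN(SiMe3)2, THF, −78 °C to rt
Reagents that add atoms: none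
Why: Wittig olefination with a semi-stabilised allylic ylide, which at −78 °C keeps its E C13=C14 geometry and reacts at its α-carbon. The geometry of the new C11=C12 bond is irrelevant because it is saturated in step 19, and the ylide is not basic enough to enolise the lactone.

Step 19
Reactants: 25 diene
Product: 26 C11–C12 saturated silyl ether (C13=C14 E; C2 epimers)
Conditions: 2-nitrobenzenesulfonylhydrazide, Et3N, CH2Cl2, rt
Reagents that add atoms: none
Why: Diimide reduction by concerted syn transfer of H2; it is strongly retarded by substitution, so the disubstituted C11=C12 bond is reduced and the trisubstituted C13=C14 bond is kept. Epoxides and lactone are inert.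

Step 20
Reactants: 26 silyl ether
Product: 27 C15 allylic alcohol (C2 epimers)
Conditions: Bu4NF, AcOH, THF, 0 °C
Reagents that add atoms: none
Why: Fluoride desilylation of the primary allylic silyl ether, buffered to spare the two epoxides and C2–H.

Step 21
Reactants: 27 allylic alcohol
Product: 29 C15 phenyl sulfone (C2 epimers), via C15 mesylate 28 (not isolated)
Conditions: MsCl, Et3N, CH2Cl2, −20 °C; then PhSO2Na, Bu4NI (cat.), DMF, rt
Reagents that add atoms: sodium benzenesulfinate, [Na+].[O-]S(=O)c1ccccc1
Why: Mesylation and in situ SN2 displacement by sulfinate (S-alkylation) at the primary allylic carbon; the sulfone ends up on the CH2 next to the CH terminus of the alkene, from which it can later be removed without allylic transposition.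

Step 22
Reactants: 29 epoxy sulfone
Product: 30 14-membered C15 sulfone with free C17 hydroxyl (C15 and C2 epimers)
Conditions: LiN(SiMe3)2, THF/DMPU, 0.002 M, −78 °C to rt
Reagents that add atoms: none
Why: Deprotonation of the allylic sulfone (more acidic than C2–H by several pK units) and intramolecular SN2 opening of the 2,2-disubstituted epoxide at its CH2 terminus, the type of closure used for 14-membered terpenoid rings with sulfur-stabilised allyl anions. The E alkene geometrically excludes attack on the C9–C10 epoxide, which would need a six- or seven-membered ring containing an E alkene, and the C17 configuration is untouched.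

Step 23
Reactants: 30 macrocyclic sulfone
Product: 31 13E macrocyclic alkene (4R,6R,9S,10S,17S; C2 epimers)
Conditions: Na(Hg), Na2HPO4, MeOH/THF, −20 °C
Reagents that add atoms: none
Why: Reductive desulfonylation; the allyl anion has a secondary (C15) and a tertiary (C13) terminus and is protonated mainly at C15, which keeps C13=C14 in place. The buffered medium spares lactone and epoxide.

Step 24
Reactants: 31 macrocyclic alkene
Product: 32 13E macrocyclic alkene, 2S epimer (2S,4R,6R,9S,10S,17S)
Conditions: DBU, toluene, 80 °C
Reagents that add atoms: none
Why: Epimerisation through the lactone enolate under thermodynamic control; the 2S epimer has the C2 methyl, the C6 chain and the C4 substituent all equatorial and should dominate. The residual 2R epimer is separated and resubmitted.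

Step 25
Reactants: 32 macrocyclic alkene
Product: 33 target hydroperoxide (2S,4R,6R,9S,10S,13S,17S,14E)
Conditions: O2, hν (visible), tetraphenylporphyrin, CH2Cl2, 0 °C
Reagents that add atoms: dioxygen, O=O
Why: Schenck ene reaction of singlet oxygen: oxygen bonds to C13 while a C15 hydrogen is transferred suprafacially and the alkene moves to C14=C15 (E). The C13 configuration follows from the exposed face of the macrocyclic alkene, and the target is separated from the C14 hydroperoxide regioisomer and the C13 epimer.

## Compound list

1 | (R)-limonene | CC1=CC[C@@H](CC1)C(C)=C | starting material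
2 | (4R)-limonene 1,2-oxide, epoxide diastereomers | CC12OC1C[C@@H](CC2)C(C)=C | intermediate
3 | (3R)-6-oxo-3-(prop-1-en-2-yl)heptanal | CC(=O)CC[C@H](CC=O)C(C)=C | intermediate
4 | ethyl 2-(triphenylphosphoranylidene)propanoate | CCOC(=O)C(C)=P(c1ccccc1)(c1ccccc1)c1ccccc1 | starting material
5 | ethyl (2E,5R)-2-methyl-8-oxo-5-(prop-1-en-2-yl)non-2-enoate | CCOC(=O)/C(C)=C/C[C@@H](CCC(C)=O)C(C)=C | intermediate
6 | triethyl phosphonoacetate | CCOC(=O)CP(=O)(OCC)OCC | starting material
7 | diethyl (2E,5R,8E)-2,8-dimethyl-5-(prop-1-en-2-yl)deca-2,8-dienedioate | CCOC(=O)/C(C)=C/C[C@@H](CC/C(C)=C/C(=O)OCC)C(C)=C | intermediate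
8 | (2E,5R,8E)-2,8-dimethyl-5-(prop-1-en-2-yl)deca-2,8-diene-1,10-diol | OC/C(C)=C/C[C@@H](CC/C(C)=C/CO)C(C)=C | intermediate
9 | bis(tert-butyldimethylsilyl) ether of 8 | CC(C)(C)[Si](C)(C)OC/C(C)=C/C[C@@H](CC/C(C)=C/CO[Si](C)(C)C(C)(C)C)C(C)=C | intermediate
10 | (2RS,3R,6E)-8-(tert-butyldimethylsilyloxy)-3-[(2E)-4-(tert-butyldimethylsilyloxy)-3-methylbut-2-en-1-yl]-2,6-dimethyloct-6-en-1-ol | CC(C)(C)[Si](C)(C)OC/C(C)=C/C[C@@H](CC/C(C)=C/CO[Si](C)(C)C(C)(C)C)C(C)CO | intermediate
11 | carboxylic acid from 10 (C3 acid, C2 epimers) | CC(C)(C)[Si](C)(C)OC/C(C)=C/C[C@@H](CC/C(C)=C/CO[Si](C)(C)C(C)(C)C)C(C)C(O)=O | intermediate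
12 | allyl ester of 11 | CC(C)(C)[Si](C)(C)OC/C(C)=C/C[C@@H](CC/C(C)=C/CO[Si](C)(C)C(C)(C)C)C(C)C(=O)OCC=C | intermediate
13 | allyl (2RS,3R,6E)-8-hydroxy-3-[(2E)-4-hydroxy-3-methylbut-2-en-1-yl]-2,6-dimethyloct-6-enoate | OC/C(C)=C/C[C@@H](CC/C(C)=C/CO)C(C)C(=O)OCC=C | intermediate
14 | bis-epoxy diol allyl ester (4S,6R,9S,10S,17S; C2 epimers) | C=CCOC(=O)C(C)[C@@H](C[C@@H]1O[C@@]1(C)CO)CC[C@]1(C)O[C@H]1CO | intermediate
15 | bis-epoxy diol acid (not isolated) | OC(=O)C(C)[C@@H](C[C@@H]1O[C@@]1(C)CO)CC[C@]1(C)O[C@H]1CO | intermediate
16 | lactone triol (4R,6R,9S,10S,17S; C2 epimers) | CC1C(=O)O[C@H](C[C@H]1CC[C@]1(C)O[C@H]1CO)[C@@](C)(O)CO | intermediate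
17 | C16 monotosylate of 16 (not isolated) | CC1C(=O)O[C@H](C[C@H]1CC[C@]1(C)O[C@H]1CO)[C@@](C)(O)COS(=O)(=O)c1ccc(C)cc1 | intermediate
18 | lactone with C16–C17 epoxide and C11 hydroxyl (4R,6R,9S,10S,17S; C2 epimers) | CC1C(=O)O[C@H](C[C@H]1CC[C@]1(C)O[C@H]1CO)[C@]1(C)CO1 | intermediate
19 | C11 epoxy aldehyde (same spatial arrangement; C10 descriptor becomes R because C11 is now CHO) | CC1C(=O)O[C@H](C[C@H]1CC[C@]1(C)O[C@H]1C=O)[C@]1(C)CO1 | intermediate
20 | 3-methylbut-2-en-1-ol (prenol) | CC(C)=CCO | starting material
21 | tert-butyldimethyl[(3-methylbut-2-en-1-yl)oxy]silane | CC(C)=CCO[Si](C)(C)C(C)(C)C | intermediate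
22 | (2E)-4-(tert-butyldimethylsilyloxy)-2-methylbut-2-en-1-ol | OC/C(C)=C/CO[Si](C)(C)C(C)(C)C | intermediate
23 | (2E)-1-bromo-4-(tert-butyldimethylsilyloxy)-2-methylbut-2-ene (not isolated) | BrC/C(C)=C/CO[Si](C)(C)C(C)(C)C | intermediate
24 | [(2E)-4-(tert-butyldimethylsilyloxy)-2-methylbut-2-en-1-yl]triphenylphosphonium bromide | CC(C)(C)[Si](C)(C)OC/C=C(\C)C[P+](c1ccccc1)(c1ccccc1)c1ccccc1.[Br-] | intermediate
25 | C11=C12 diene, C15 silyl ether (C11=C12 E/Z, 13E; C2 epimers) | CC1C(=O)O[C@H](C[C@H]1CC[C@]1(C)O[C@H]1C=C/C(C)=C/CO[Si](C)(C)C(C)(C)C)[C@]1(C)CO1 | intermediate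
26 | C11–C12 saturated C15 silyl ether (13E; C2 epimers) | CC1C(=O)O[C@H](C[C@H]1CC[C@]1(C)O[C@H]1CC/C(C)=C/CO[Si](C)(C)C(C)(C)C)[C@]1(C)CO1 | intermediate
27 | C15 allylic alcohol (C2 epimers) | CC1C(=O)O[C@H](C[C@H]1CC[C@]1(C)O[C@H]1CC/C(C)=C/CO)[C@]1(C)CO1 | intermediate
28 | C15 mesylate (not isolated) | CC1C(=O)O[C@H](C[C@H]1CC[C@]1(C)O[C@H]1CC/C(C)=C/COS(C)(=O)=O)[C@]1(C)CO1 | intermediate
29 | C15 phenyl sulfone with C16–C17 epoxide (C2 epimers) | CC1C(=O)O[C@H](C[C@H]1CC[C@]1(C)O[C@H]1CC/C(C)=C/CS(=O)(=O)c1ccccc1)[C@]1(C)CO1 | intermediate
30 | 14-membered C15 phenyl sulfone, C17 hydroxyl (C15 and C2 epimers) | CC1C(=O)O[C@@H]2C[C@H]1CC[C@]1(C)O[C@H]1CC/C(C)=C/C(S(=O)(=O)c1ccccc1)C[C@]2(C)O | intermediate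
31 | 13E macrocyclic alkene (4R,6R,9S,10S,17S; C2 epimers) | CC1C(=O)O[C@@H]2C[C@H]1CC[C@]1(C)O[C@H]1CC/C(C)=C/CC[C@]2(C)O | intermediate
32 | 13E macrocyclic alkene (2S,4R,6R,9S,10S,17S) | C[C@@H]1C(=O)O[C@@H]2C[C@H]1CC[C@]1(C)O[C@H]1CC/C(C)=C/CC[C@]2(C)O | intermediate
33 | target hydroperoxide (2S,4R,6R,9S,10S,13S,17S,14E) | C[C@@H]1C(=O)O[C@@H]2C[C@H]1CC[C@]1(C)O[C@H]1CC[C@](C)(OO)/C=C/C[C@]2(C)O | target

## Step count and least certain steps

Total: 25 steps. Longest linear sequence: 22 steps (1–14, then 18–25); the C5 branch (15–17) has 3 steps.

**Step 11 (key step).** The most likely failure is incomplete or facially eroded oxygen transfer at one of the two alkenes. The mono- and bis-epoxy alcohols bind titanium more strongly than the substrate, so the catalyst may be inhibited, and a stalled reaction also gives the fully substituted C9 and C17 oxirane carbons time to be opened under titanium assistance.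
Fallback: reagent control without the hydroxyl handle. Starting from 12, Shi epoxidation is run with the enantiomer of the D-fructose-derived ketone (made from L-sorbose), KHSO5, K2CO3, MeCN/dimethoxymethane/H2O, 0 °C. Its dioxirane gives S,S epoxides from E trisubstituted alkenes of this pattern and does not react with the terminal allyl ester alkene. The product is the bis-epoxy bis-silyl ether F1, and Bu4NF returns the route to 14.

**Step 25.** Two selectivities are at risk. Regioselectivity is threatened by hydrogen abstraction from the C13 methyl group, which lies on the same side of the E alkene as C15 and would put oxygen on C14 with an exocyclic alkene. Facial selectivity at C13 rests only on the ring conformation.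
Fallback: ionic, Markovnikov delivery of the peroxide. Starting from 32:
- the C17 hydroxyl is silylated (Me3SiCl, imidazole) to the trimethylsilyl ether F2, so that it cannot capture a bromonium ion;
- an N-bromo reagent (1,3-dibromo-5,5-dimethylhydantoin) with anhydrous ethereal H2O2 at −40 °C adds Br and OOH anti, with OOH on the tertiary C13, to give the β-bromo hydroperoxide F3;
- 2-methoxypropene with pyridinium tosylate gives the peroxyketal F4;
- DBU removes HBr, necessarily towards C15 because C13 has no hydrogen, to give the 14E peroxyketal F5;
- pyridinium tosylate in methanol releases both protecting groups and returns to 33.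

The peroxide enters anti to the electrophile, so this sequence is complementary in facial sense to the ene reaction.

**Step 22.** Attack on the hindered epoxide CH2 at high dilution is slow. This gives the allyl sulfone anion time to be consumed by acylation at the lactone carbonyl or by proton transfer from C2, and it gives oligomerisation a chance.
Fallback: take the lactone out of play. Starting from 29:
- i-Bu2AlH at −78 °C gives the lactol F6;
- TBSCl/imidazole gives the silyl acetal F7;
- cyclisation can now be forced (n-BuLi or LiN(SiMe3)2, THF/DMPU, rt) to the macrocyclic silyl acetal F8;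
- Bu4NF gives the lactol F9;
- TEMPO (cat.)/PhI(OAc)2 oxidises it back to the lactone, returning at 30.

**Step 12.** Titanium-bound nucleophiles (isopropoxide, or a second acid molecule) may open the C9–C10 epoxy alcohol at C9, or the acid may attack the tertiary C17 (7-endo) instead of C4.
Fallback: SN2 opening by the carboxylate without a Lewis acid. Starting from 14:
- both primary hydroxyls are silylated (Et3SiCl, imidazole) to the bis-triethylsilyl ether F10, which rules out Payne rearrangement;
- Pd(PPh3)4/morpholine gives the acid F11;
- Cs2CO3 in DMF at 60 °C closes the lactone at the only SN2-accessible carbon, C4, to give F12;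
- Bu4NF returns to 16.

**Step 24.** The thermodynamic preference for the equatorial C2 methyl may be too small for a clean convergence, and the hot base may also move the acyl group to the C17 hydroxyl.
Fallback: separate the epimers early by enzyme. Starting from 10, a lipase (Pseudomonas cepacia lipase, vinyl acetate) acylates the two C2 epimers of this 2-methyl primary alcohol at different rates. The 2S fraction is obtained either as unreacted alcohol or as the acetate F13, which is cleaved with K2CO3/MeOH. It re-enters the route at 10 as a single epimer, and all later compounds are then single C2 epimers.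

## Further compounds

F1 | step 11 | bis-epoxy bis(tert-butyldimethylsilyl) ether allyl ester | C=CCOC(=O)C(C)[C@@H](C[C@@H]1O[C@@]1(C)CO[Si](C)(C)C(C)(C)C)CC[C@]1(C)O[C@H]1CO[Si](C)(C)C(C)(C)C
F2 | step 25 | C17 O-trimethylsilyl ether of 32 | C[C@@H]1C(=O)O[C@@H]2C[C@H]1CC[C@]1(C)O[C@H]1CC/C(C)=C/CC[C@]2(C)O[Si](C)(C)C
F3 | step 25 | (13S,14R)-14-bromo-13-hydroperoxide | C[C@@H]1C(=O)O[C@@H]2C[C@H]1CC[C@]1(C)O[C@H]1CC[C@](C)(OO)[C@H](Br)CC[C@]2(C)O[Si](C)(C)C
F4 | step 25 | 14-bromo 13-(2-methoxyprop-2-yl) peroxyketal | C[C@@H]1C(=O)O[C@@H]2C[C@H]1CC[C@]1(C)O[C@H]1CC[C@](C)(OOC(C)(C)OC)[C@H](Br)CC[C@]2(C)O[Si](C)(C)C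
F5 | step 25 | 14E 13-(2-methoxyprop-2-yl) peroxyketal, C17 silyl ether | C[C@@H]1C(=O)O[C@@H]2C[C@H]1CC[C@]1(C)O[C@H]1CC[C@](C)(OOC(C)(C)OC)/C=C/C[C@]2(C)O[Si](C)(C)C
F6 | step 22 | lactol of 29 | CC1C(O)O[C@H](C[C@H]1CC[C@]1(C)O[C@H]1CC/C(C)=C/CS(=O)(=O)c1ccccc1)[C@]1(C)CO1
F7 | step 22 | O-tert-butyldimethylsilyl lactol of 29 | CC1C(O[Si](C)(C)C(C)(C)C)O[C@H](C[C@H]1CC[C@]1(C)O[C@H]1CC/C(C)=C/CS(=O)(=O)c1ccccc1)[C@]1(C)CO1
F8 | step 22 | macrocyclic C15 sulfone, O-silyl lactol | CC1C(O[Si](C)(C)C(C)(C)C)O[C@@H]2C[C@H]1CC[C@]1(C)O[C@H]1CC/C(C)=C/C(S(=O)(=O)c1ccccc1)C[C@]2(C)O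
F9 | step 22 | macrocyclic C15 sulfone, lactol | CC1C(O)O[C@@H]2C[C@H]1CC[C@]1(C)O[C@H]1CC/C(C)=C/C(S(=O)(=O)c1ccccc1)C[C@]2(C)O
F10 | step 12 | bis-epoxy bis(triethylsilyl) ether allyl ester | C=CCOC(=O)C(C)[C@@H](C[C@@H]1O[C@@]1(C)CO[Si](CC)(CC)CC)CC[C@]1(C)O[C@H]1CO[Si](CC)(CC)CC
F11 | step 12 | bis-epoxy bis(triethylsilyl) ether acid | OC(=O)C(C)[C@@H](C[C@@H]1O[C@@]1(C)CO[Si](CC)(CC)CC)CC[C@]1(C)O[C@H]1CO[Si](CC)(CC)CC
F12 | step 12 | lactone with C17 hydroxyl and C11, C16 triethylsilyl ethers | CC1C(=O)O[C@H](C[C@H]1CC[C@]1(C)O[C@H]1CO[Si](CC)(CC)CC)[C@@](C)(O)CO[Si](CC)(CC)CC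
F13 | step 24 | acetate of the 2S epimer of 10 | CC(=O)OC[C@@H](C)[C@@H](C/C=C(\C)CO[Si](C)(C)C(C)(C)C)CC/C(C)=C/CO[Si](C)(C)C(C)(C)C
A1 | alternative 1 | open-chain C11 iodide with C12 phenyl sulfone and C17 triethylsilyl ether | C[C@@H]1C(=O)O[C@H](C[C@H]1CC[C@]1(C)O[C@H]1CI)[C@](C)(CC/C=C(\C)CS(=O)(=O)c1ccccc1)O[Si](CC)(CC)CC
A2 | alternative 1 | 14-membered C12 phenyl sulfone, C17 triethylsilyl ether | C[C@@H]1C(=O)O[C@@H]2C[C@H]1CC[C@]1(C)O[C@H]1CC(S(=O)(=O)c1ccccc1)/C(C)=C/CC[C@]2(C)O[Si](CC)(CC)CC
A3 | alternative 2 | C4 aldehyde with C17 benzoate | O=C[C@@](C)(OC(=O)c1ccccc1)CC/C=C(\C)CO[Si](C)(C)C(C)(C)C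
A4 | alternative 2 | 1,3-dimethoxy-2-methyl-1-(trimethylsilyloxy)buta-1,3-diene | COC(=C)C(C)=C(OC)O[Si](C)(C)C
A5 | alternative 2 | 6-substituted 4-methoxy-3-methyl-5,6-dihydropyran-2-one | CC1=C(OC)C[C@@H](OC1=O)[C@@](C)(OC(=O)c2ccccc2)CC/C=C(\C)CO[Si](C)(C)C(C)(C)C
A6 | alternative 3 | E thioenoate with C4/C17 acetonide | CCSC(=O)/C=C/C[C@H]1OC(C)(C)O[C@@]1(C)CC/C=C(\C)CO[Si](C)(C)C(C)(C)C
A7 | alternative 3 | C7 Grignard reagent | Br[Mg]CC/C(C)=C/COCc1ccc(OC)cc1
A8 | alternative 3 | C2-methyl C6-alkyl thioester | CCSC(=O)[C@@H](C)[C@H](CC/C(C)=C/COCc1ccc(OC)cc1)C[C@H]1OC(C)(C)O[C@@]1(C)CC/C=C(\C)CO[Si](C)(C)C(C)(C)C
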